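Readings and results were generated by integration for an exercise, noise included.

45.0% of the charged partner was not held as target at 5.00 min in the summer run, which is the flask asked about, and I carried that figure as the stall share, the fraction of charged partner not held as target once target stops rising.

in all of them: substrate 0.40 M; initiator 40 mM

|  | partner | remark | time |
|---|---|---|---|
| summer | 0.36 M | the very flask that is asked about, followed so far |  |
| noon | 0.18 M | run made earlier |  |
| flask | 0.360 M |  | 10 min |

summer run (percent of the substrate charged)

| time / min | target / % |
|---|---|
| 0.667 | 25.6 |
| 1.00 | 32.2 |
| 1.33 | 37.7 |
| 2.50 | 45.6 |
| 3.00 | 46.6 |
| 5.00 | 49.5 |
| 8.00 | 49.0 |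

noon run (percent of the substrate charged)

| time / s | target / % |
|---|---|
| 12.0 | 4.6 |
| 25.0 | 9.8 |
| 40.0 | 12.9 |
| 50.0 | 15.0 |
| 60.0 | 16.3 |
| 80.0 | 19.2 |

(standard deviation of a reading: 0.5 percentage points)

- percent here means substrate units held: one ended chains A or side product counts as two
- what is taken out of target is counted as made
- what may be going on: 2 initiating radical -> ended chains B; 2 chain carrier -> ended chains A; partner + chain carrier -> target + initiating radical; substrate + initiating radical <-> chain carrier; substrate + target -> side product; initiator -> 2 initiating radical
- additions bring no volume worth counting

- south-east: at 10 min add partner, 50.0% of the amount charged, then wait 10 min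
- west: at 10 min add substrate, 50.0% of the amount charged, then wait 10 min
- north-east: change nothing and wait 10 min more
- north: at 10 min take out 90% of the target then present, then wait 10 min

- target, in percent of the substrate first charged, at 10 min
- what to do for the largest gain in target; "none" if nothing gains more than 2 percentage points (south-east / west / north-east / north / none)
- target present, with what was taken out counted in, in percent of the substrate first charged, after south-east
- target present, with what was taken out counted in, in percent of the substrate first charged, after west

I ran the flask in slow motion. In the first instants, initiator splits into initiating radical, this adds to substrate to give chain carrier, and chain carrier meets partner to give target and a fresh initiating radical; two chain carriers meeting end as ended chains A. The noon run already held 4.6% target at 12.0 s.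

In the middle, the summer run kept 64.2% of its partner at 1.00 min and the noon run 63.8% at 1 min, though summer charged twice the partner. So at equal times partner had fallen by like fractions in the two runs, which I read as first order in partner. The noon run had made half the target by then, so its substrate stood higher, yet the shares matched, and I took the share to be hardly touched by substrate.

At the end, target went from 45.6% at 2.50 min to 49.5% at 5.00 min, then read 49.0% at 8.00 min, a drop of one scatter, 0.5 percentage points. The rise stopped with partner free, so partner did not stop it, and I expected added partner to stay free. My own reckoning put the flask at its last reading, 49.0%, a little above the forecast.

The forecast gave 48.8% (47.8% to 49.8%) at 10 min, best move none, 47.3% after south-east and 45.8% after west, on the ground “Extra partner or substrate therefore makes no new target”.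

The flask gave 48.0% at 10 min, best move none, with 45.0% after south-east and 39.3% after west, 6.5 points below the forecast.

    2 initiating radical → ended chains B (k = 1.00 × 10⁶ /M/s)
    2 chain carrier → ended chains A (k = 4.00 × 10⁶ /M/s)
    partner + chain carrier → target + initiating radical (k = 680 /M/s)
    substrate + initiating radical ⇌ chain carrier (K = 1.60 × 10⁶ /M, k = 9800 /M/s)
    substrate + target → side product (k = 0.00120 /M/s)
    initiator → 2 initiating radical (k = 0.0250 /s)

The addition in west took free substrate from 24.3% to 74.3% of the charge. Target ended lower after west by 8.7 points, and lower after north-east by 3 points. The flask's partner stood at 42.4% at 10.0 min, 2.6 points below the stall share. In the neighbour flask with 1.0 M of substrate, partner also stood at 42.3%. The stall share gives that neighbour 19.8% of its substrate as target made; it held 13.4% as target and 14.8% as side product, which counts two, together 20.8%.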